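**Retrosynthetic overview**
The strategy rests on the four contiguous oxygens at C5, C6, C7 and C8 of ring A. They are read as a flavone-5,8-quinone whose only free double bond, C6=C7, takes the last two methoxyls.
Target 17 ⇐ benzyl ether 16 (hydrogenolysis) ⇐ hydroquinone 15 (O-methylation) ⇐ 6,7-dimethoxyquinone 14 (reduction).
Key disconnection: the C6–O and C7–O bonds of 14, from 6,7-dibromoquinone 11 and sodium methoxide 12.
11 ⇐ 5,8-dihydroxyflavone 9 (oxidative bromination) ⇐ 5-hydroxyflavone 7 (para-hydroxylation at C8) ⇐ chalcone 5 ⇐ aldehyde 3 + acetophenone 4.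
Ring order: rings A and B are bought; ring C is closed in step 3; no ring is formed afterwards.

Key step: step 6

Remark: the first methoxide is assumed to enter at C6, conjugate to the more electrophilic C8 carbonyl; entry at C7 first would lead to the same product 14.
Remark: in step 5 ring bromination is assumed to precede oxidation; if the order were reversed, the HBr released would add to the oxidised ring A and the same product 11 would result.
Remark: the acetophenones used only in the fallbacks (F1, F7) are assumed to be purchasable from specialist suppliers.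

**Route**

Step 1
Reactants: 1 3-hydroxy-4,5-dimethoxybenzaldehyde; 2 benzyl bromide
Product: 3 3-(benzyloxy)-4,5-dimethoxybenzaldehyde
Conditions: BnBr, K2CO3, DMF, 60 °C
Reagents that add atoms: benzyl bromide 2, BrCc1ccccc1
Why: Williamson ether synthesis, in which the phenoxide of 1 is alkylated by the benzylic bromide (SN2), giving a benzyl ether that masks the only free hydroxyl of ring B through the basic, oxidative and methylating steps until the final hydrogenolysis.

Step 2
Reactants: 3 3-(benzyloxy)-4,5-dimethoxybenzaldehyde; 4 2',6'-dihydroxyacetophenone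
Product: 5 (E)-3-[3-(benzyloxy)-4,5-dimethoxyphenyl]-1-(2,6-dihydroxyphenyl)prop-2-en-1-one
Conditions: KOH (50% aq.), EtOH, 0 °C to rt; then aq. HCl to pH 3
Reagents that add atoms: none
Why: Claisen–Schmidt condensation, in which the enolate of 4 adds to the non-enolisable aldehyde 3 and the aldol dehydrates by E1cB elimination to the thermodynamically preferred E-enone, a geometry that disappears once ring C is aromatised.

Step 3
Reactants: 5 (E)-3-[3-(benzyloxy)-4,5-dimethoxyphenyl]-1-(2,6-dihydroxyphenyl)prop-2-en-1-one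
Product: 7 3'-benzyloxy-5-hydroxy-4',5'-dimethoxyflavone, via 5-hydroxyflavanone 6 (not isolated)
Conditions: I2 (10 mol%), DMSO, 130 °C; aq. Na2S2O3 work-up
Reagents that add atoms: none
Why: Oxidative cyclisation of a 2'-hydroxychalcone with I2/DMSO, in which oxa-Michael closure of ring C gives flavanone 6, alpha-iodination and loss of HI give the flavone and DMSO reoxidises HI to I2; because 4 is symmetric either hydroxyl closes to the same product, and the racemic C2 centre of 6 is removed by the dehydrogenation.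

Step 4
Reactants: 7 3'-benzyloxy-5-hydroxy-4',5'-dimethoxyflavone
Product: 9 3'-benzyloxy-5,8-dihydroxy-4',5'-dimethoxyflavone, via potassium flavon-8-yl sulfate 8 (not isolated)
Conditions: K2S2O8, KOH (aq.), pyridine, 0 °C to rt; then aq. HCl, Na2SO3, 90 °C
Reagents that add atoms: potassium peroxodisulfate K2S2O8, [K+].[K+].[O-]S(=O)(=O)OOS(=O)(=O)[O-]
Why: Elbs persulfate oxidation, in which the 5-phenoxide attacks a peroxide oxygen of the persulfate through its para carbon C8 and acid hydrolysis of the aryl sulfate 8 frees the 8-hydroxyl, while ring B carries no free phenol and should stay untouched.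

Step 5
Reactants: 9 3'-benzyloxy-5,8-dihydroxy-4',5'-dimethoxyflavone
Product: 11 2-[3-(benzyloxy)-4,5-dimethoxyphenyl]-6,7-dibromo-4H-chromene-4,5,8-trione, via 6,7-dibromo-5,8-dihydroxyflavone 10 (not isolated)
Conditions: Br2 (3.0 equiv, slow addition), AcOH–CHCl3, 0 °C to rt
Reagents that add atoms: bromine, BrBr
Why: Oxidative bromination of a p-hydroquinone, in which ring A, by far the most nucleophilic arene of 9, is brominated at C6 and C7 (its only free positions) and the third equivalent of Br2 oxidises 10 to the quinone, so that the less activated ring B should meet no free bromine when the reagent is added slowly and held at three equivalents.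

Step 6
Reactants: 11 2-[3-(benzyloxy)-4,5-dimethoxyphenyl]-6,7-dibromo-4H-chromene-4,5,8-trione; 12 sodium methoxide
Product: 14 2-[3-(benzyloxy)-4,5-dimethoxyphenyl]-6,7-dimethoxy-4H-chromene-4,5,8-trione, via 7-bromo-6-methoxyquinone 13 (not isolated)
Conditions: NaOMe (2.2 equiv), dry MeOH–THF, −20 to 0 °C; AcOH quench
Reagents that add atoms: sodium methoxide 12, C[O-].[Na+]
Why: Nucleophilic vinylic substitution by addition–elimination, in which methoxide adds to the bromine-bearing C6 of 11 (a vinylogous acyl bromide), the enolate expels bromide to give 13, and the same sequence at C7 gives 14, forming the C6–O and C7–O bonds. The closest known reaction is the conversion of 2,3-dihalo-1,4-naphthoquinones into 2,3-dialkoxy-1,4-naphthoquinones with sodium alkoxides. No ring is closed and no stereocentre is created. The step needs site selectivity for C6 and C7 over C2 and C8a, where attack would open ring C; the substrate secures it because the other quinone double bond is the fully substituted C4a=C8a ring fusion and because the bromine-bearing carbons are both more electrophilic and carry the better leaving group. The second substitution is slower, since 13 is already a vinylogous ester, so the mixture is warmed from −20 to 0 °C with only a slight excess of NaOMe in dry solvent, which also keeps hydroxide from forming hydroxyquinones.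

Step 7
Reactants: 14 2-[3-(benzyloxy)-4,5-dimethoxyphenyl]-6,7-dimethoxy-4H-chromene-4,5,8-trione
Product: 15 3'-benzyloxy-5,8-dihydroxy-6,7,4',5'-tetramethoxyflavone
Conditions: Na2S2O4, THF–H2O, rt, N2
Reagents that add atoms: none
Why: Dithionite reduction of a p-quinone to its hydroquinone by two electron transfers and protonation, conditions under which the pyranone carbonyl, the aryl methyl ethers and the benzyl ether are not reduced.

Step 8
Reactants: 15 3'-benzyloxy-5,8-dihydroxy-6,7,4',5'-tetramethoxyflavone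
Product: 16 3'-benzyloxy-5,6,7,8,4',5'-hexamethoxyflavone
Conditions: (CH3O)2SO2 (excess), K2CO3, degassed acetone, reflux, N2; aq. NH3 quench
Reagents that add atoms: dimethyl sulfate, COS(=O)(=O)OC
Why: Exhaustive Williamson-type O-methylation of both phenols, in which the hydrogen-bonded 5-hydroxyl reacts more slowly than the 8-hydroxyl (hence excess reagent and prolonged reflux) and exclusion of air keeps the electron-rich hydroquinone from reverting to 14.

Step 9
Reactants: 16 3'-benzyloxy-5,6,7,8,4',5'-hexamethoxyflavone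
Product: 17 3'-hydroxy-5,6,7,8,4',5'-hexamethoxyflavone
Conditions: H2 (1 atm), 10% Pd/C, EtOAc–MeOH, rt
Reagents that add atoms: none
Why: Catalytic hydrogenolysis of the benzylic C–O bond over Pd/C, which should leave the six methyl ethers and, at 1 atm and room temperature with the reaction stopped after uptake of one equivalent of H2, the C2=C3 bond of the pyranone intact.

**Compound list**
1 | 3-hydroxy-4,5-dimethoxybenzaldehyde | COc1cc(C=O)cc(O)c1OC | starting material
2 | benzyl bromide | BrCc1ccccc1 | starting material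
3 | 3-(benzyloxy)-4,5-dimethoxybenzaldehyde | COc1cc(C=O)cc(OCc2ccccc2)c1OC | intermediate
4 | 2',6'-dihydroxyacetophenone | CC(=O)c1c(O)cccc1O | starting material
5 | (E)-3-[3-(benzyloxy)-4,5-dimethoxyphenyl]-1-(2,6-dihydroxyphenyl)prop-2-en-1-one | O=C(/C=C/c1cc(OC)c(OC)c(OCc2ccccc2)c1)c1c(O)cccc1O | intermediate
6 | 2-[3-(benzyloxy)-4,5-dimethoxyphenyl]-5-hydroxychroman-4-one (racemic, not isolated) | O=C1CC(c2cc(OC)c(OC)c(OCc3ccccc3)c2)Oc2cccc(O)c21 | intermediate
7 | 3'-benzyloxy-5-hydroxy-4',5'-dimethoxyflavone | O=c1cc(-c2cc(OC)c(OC)c(OCc3ccccc3)c2)oc2cccc(O)c12 | intermediate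
8 | potassium 2-[3-(benzyloxy)-4,5-dimethoxyphenyl]-5-hydroxy-4-oxo-4H-chromen-8-yl sulfate (not isolated) | O=c1cc(-c2cc(OC)c(OC)c(OCc3ccccc3)c2)oc2c(OS(=O)(=O)[O-])ccc(O)c12.[K+] | intermediate
9 | 3'-benzyloxy-5,8-dihydroxy-4',5'-dimethoxyflavone | O=c1cc(-c2cc(OC)c(OC)c(OCc3ccccc3)c2)oc2c(O)ccc(O)c12 | intermediate
10 | 3'-benzyloxy-6,7-dibromo-5,8-dihydroxy-4',5'-dimethoxyflavone (not isolated) | O=c1cc(-c2cc(OC)c(OC)c(OCc3ccccc3)c2)oc2c(O)c(Br)c(Br)c(O)c12 | intermediate
11 | 2-[3-(benzyloxy)-4,5-dimethoxyphenyl]-6,7-dibromo-4H-chromene-4,5,8-trione | O=C1C(Br)=C(Br)C(=O)c2oc(-c3cc(OC)c(OC)c(OCc4ccccc4)c3)cc(=O)c21 | intermediate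
12 | sodium methoxide (NaOMe) | C[O-].[Na+] | starting material
13 | 2-[3-(benzyloxy)-4,5-dimethoxyphenyl]-7-bromo-6-methoxy-4H-chromene-4,5,8-trione (not isolated) | O=C1C(OC)=C(Br)C(=O)c2oc(-c3cc(OC)c(OC)c(OCc4ccccc4)c3)cc(=O)c21 | intermediate
14 | 2-[3-(benzyloxy)-4,5-dimethoxyphenyl]-6,7-dimethoxy-4H-chromene-4,5,8-trione | O=C1C(OC)=C(OC)C(=O)c2oc(-c3cc(OC)c(OC)c(OCc4ccccc4)c3)cc(=O)c21 | intermediate
15 | 3'-benzyloxy-5,8-dihydroxy-6,7,4',5'-tetramethoxyflavone | O=c1cc(-c2cc(OC)c(OC)c(OCc3ccccc3)c2)oc2c(O)c(OC)c(OC)c(O)c12 | intermediate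
16 | 3'-benzyloxy-5,6,7,8,4',5'-hexamethoxyflavone | COc1cc(-c2cc(=O)c3c(OC)c(OC)c(OC)c(OC)c3o2)cc(OCc2ccccc2)c1OC | intermediate
17 | 3'-hydroxy-5,6,7,8,4',5'-hexamethoxyflavone | COc1cc(-c2cc(=O)c3c(OC)c(OC)c(OC)c(OC)c3o2)cc(O)c1OC | target

**Step count and risks**
Total steps: 9. Longest linear sequence: 9 steps (1 → 3 → 5 → 7 → 9 → 11 → 14 → 15 → 16 → 17).

Step 6 (key step). What may go wrong: attack of methoxide at C2 or C8a with opening of ring C, electron transfer from methoxide to the quinone, or stalling after the first substitution. Fallback: the route sets out again from aldehyde 3 and brings ring A in fully methoxylated. Claisen–Schmidt condensation of 3 with 2'-hydroxy-3',4',5',6'-tetramethoxyacetophenone F1 (KOH, EtOH) should give the chalcone (E)-3-[3-(benzyloxy)-4,5-dimethoxyphenyl]-1-(2-hydroxy-3,4,5,6-tetramethoxyphenyl)prop-2-en-1-one F2. Catalytic I2 in DMSO at 130 °C should then close ring C by way of the tetramethoxyflavanone F3 and dehydrogenate it to 16, where the route is rejoined before step 9. No quinone is exposed to alkoxide on this path.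

Step 5. What may go wrong: electrophilic bromination of ring B at C2' or C6' once ring A is consumed, or acid cleavage of the benzyl ether by the HBr released. Fallback: the route sets out from 9 and delivers bromine only as nucleophilic bromide. Oxidation of 9 with Ag2O (MgSO4, THF) should give the flavone-5,8-quinone 2-[3-(benzyloxy)-4,5-dimethoxyphenyl]-4H-chromene-4,5,8-trione F4. 1,4-Addition of HBr (48% aq., 1.1 equiv, AcOH–THF, 0 °C) should give 3'-benzyloxy-6-bromo-5,8-dihydroxy-4',5'-dimethoxyflavone F5 (the 7-bromo isomer would serve equally). Reoxidation with Ag2O should give the bromoquinone 2-[3-(benzyloxy)-4,5-dimethoxyphenyl]-6-bromo-4H-chromene-4,5,8-trione F6. A second HBr addition at the remaining quinone carbon gives 10, this time isolated, and a last Ag2O oxidation gives 11, where the route is rejoined before step 6.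

Step 4. What may go wrong: low conversion in the persulfate hydroxylation, over-oxidation, or opening of ring C in aqueous alkali. Fallback: the route sets out from aldehyde 3 with the C8 oxygen already in the acetophenone. Claisen–Schmidt condensation of 3 with 2'-hydroxy-3',6'-dimethoxyacetophenone F7 should give the chalcone (E)-3-[3-(benzyloxy)-4,5-dimethoxyphenyl]-1-(2-hydroxy-3,6-dimethoxyphenyl)prop-2-en-1-one F8. I2 in DMSO should convert it by way of the 5,8-dimethoxyflavanone F9 into 3'-benzyloxy-5,8,4',5'-tetramethoxyflavone F10. Oxidative demethylation of the para-dimethoxy ring A with (NH4)2Ce(NO3)6 (MeCN–H2O, 0 °C) should give the quinone F4 of the preceding fallback. Reduction with Na2S2O4 then gives 9, where the route is rejoined before step 5.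

**Further compounds**
F1 | step 6 | 2'-hydroxy-3',4',5',6'-tetramethoxyacetophenone | CC(=O)c1c(O)c(OC)c(OC)c(OC)c1OC
F2 | step 6 | (E)-3-[3-(benzyloxy)-4,5-dimethoxyphenyl]-1-(2-hydroxy-3,4,5,6-tetramethoxyphenyl)prop-2-en-1-one | O=C(/C=C/c1cc(OC)c(OC)c(OCc2ccccc2)c1)c1c(O)c(OC)c(OC)c(OC)c1OC
F3 | step 6 | 2-[3-(benzyloxy)-4,5-dimethoxyphenyl]-5,6,7,8-tetramethoxychroman-4-one (racemic) | O=C1CC(c2cc(OC)c(OC)c(OCc3ccccc3)c2)Oc2c(OC)c(OC)c(OC)c(OC)c21
F4 | step 5 | 2-[3-(benzyloxy)-4,5-dimethoxyphenyl]-4H-chromene-4,5,8-trione | O=C1C=CC(=O)c2oc(-c3cc(OC)c(OC)c(OCc4ccccc4)c3)cc(=O)c21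
F5 | step 5 | 3'-benzyloxy-6-bromo-5,8-dihydroxy-4',5'-dimethoxyflavone | O=c1cc(-c2cc(OC)c(OC)c(OCc3ccccc3)c2)oc2c(O)cc(Br)c(O)c12
F6 | step 5 | 2-[3-(benzyloxy)-4,5-dimethoxyphenyl]-6-bromo-4H-chromene-4,5,8-trione | O=C1C(Br)=CC(=O)c2oc(-c3cc(OC)c(OC)c(OCc4ccccc4)c3)cc(=O)c21
F7 | step 4 | 2'-hydroxy-3',6'-dimethoxyacetophenone | CC(=O)c1c(O)c(OC)ccc1OC
F8 | step 4 | (E)-3-[3-(benzyloxy)-4,5-dimethoxyphenyl]-1-(2-hydroxy-3,6-dimethoxyphenyl)prop-2-en-1-one | O=C(/C=C/c1cc(OC)c(OC)c(OCc2ccccc2)c1)c1c(O)c(OC)ccc1OC
F9 | step 4 | 2-[3-(benzyloxy)-4,5-dimethoxyphenyl]-5,8-dimethoxychroman-4-one (racemic) | O=C1CC(c2cc(OC)c(OC)c(OCc3ccccc3)c2)Oc2c(OC)ccc(OC)c21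
F10 | step 4 | 3'-benzyloxy-5,8,4',5'-tetramethoxyflavone | O=c1cc(-c2cc(OC)c(OC)c(OCc3ccccc3)c2)oc2c(OC)ccc(OC)c12
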